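Temperature is what separates green, blue and teal, which all hold L at 0.050 M for 2.0 min, and I want to know which ends with the most J.

| flask | L | temperature | remark | time |
|---|---|---|---|---|
| eta | 0.070 M | 0 °C | run made earlier |  |
| epsilon | 0.11 M | 25 °C | run made earlier |  |
| green | 0.050 M | 25 °C |  | 2.0 min |
| blue | 0.050 M | 45 °C |  | 2.0 min |
| teal | 0.050 M | 5 °C |  | 2.0 min |

- eta (time / min: J / %, L / %): 0.500: 0, 95; 0.667: 2, 95; 1.50: 10, 90; 5.00: 16, 67
- epsilon (time / s: J / %, L / %): 10.0: 15, 74; 25.0: 28, 46; 50.0: 32, 27; 80.0: 32, 16

(standard deviation of a reading: 2 percentage points)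



- the flask that comes out highest in amount of J, in percent of the L charged, or "all alike" when all lie within 1.5 percentage points (green / blue / teal / all alike)
- J at the end, in percent of the L charged, green
- J at the end, in percent of the L charged, blue
- J at the end, in percent of the L charged, teal

A rate constant says what share of [L] goes per unit time, so if L falls first-order, one reading from each run, taken with L at a like level, gives one: 0.0301 s⁻¹ from L at 74% in epsilon and 0.00133 s⁻¹ from L at 67% in eta. Their quotient, 22.6, is my reading of how much faster L falls at 25 °C than at 0 °C. I assume that one clock carries every step, that its logarithm runs straight in temperature, and that percentages do not depend on the charge. J offers a check, since it played no part in that quotient: eta's last reading counts as 13.3 s of epsilon, and there J reads 16%, while epsilon's nearest reading, at 10.0 s, gives 15%.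

In epsilon J reads 32% at 50.0 s and 32% at 80.0 s, while L falls from 27% to 16%. So in epsilon, within the scatter of a reading, J, an intermediate, is being lost about as fast as it is made. Before this crest making leads, and after it loss leads. I put the crest midway, at 65.0 s. On the clock, 2.0 min matches that crest at 20.1 °C, the crossing temperature: with the time held at 2.0 min, I expect a flask below it to be still climbing at the end, and a flask above it to be past its crest.

Teal at 5 °C lies below it. Its 2.0 min counts as 9.92 s of epsilon, so I expect J near 15%. Green at 25 °C lies above it, at 1.85 crest times, so I expect J a little under the crest. Blue at 45 °C counts as 1450 s, beyond the last reading, so I expect it lower still. I commit to green.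

The forecast also names green, with green 29% (22% to 36%), blue 3% (0% to 20%) and teal 11.5% (7% to 17%), which is lower than my teal. Of blue it warns: “the plateau might instead mean J is stable”.

The flasks give green 27.4%, blue 4.16% and teal 12.6%, so green is highest.

    L ⇌ D (K = 300, k = 0.00570 s⁻¹, Ea = 84.0 kJ mol⁻¹, ΔH = −25.0 kJ mol⁻¹)
    L ⇌ G (K = 1.90, k = 0.0110 s⁻¹, Ea = 89.0 kJ mol⁻¹, ΔH = 3.00 kJ mol⁻¹)
    L ⇌ J (K = 4.30, k = 0.0170 s⁻¹, Ea = 89.0 kJ mol⁻¹, ΔH = −25.0 kJ mol⁻¹)
    J ⇌ E (K = 12.0, k = 0.00610 s⁻¹, Ea = 74.0 kJ mol⁻¹, ΔH = 11.0 kJ mol⁻¹)
    (constants at 25 °C)

Green, above 20.1 °C, held J at 32.3% after 1.00 min and has come down since, while teal, below it, climbed from 6.96%. A repeat of teal at 20 °C stands at the crossing temperature, so on the clock its 2.0 min counts as 64.3 s, about the crest time. It ends with L at 16.7% and E at 10.6%, and its J stands at 31.9%, above green's 27.4%.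

All runs are simulated for substances that don't exist; scatter was added.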